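**Retrosynthetic overview**

1. Target ring numbering: N1(H)–C2(=O)–C3H2–C4(H)(undecyl)–N5–C6–C8–N9–C10–C13–N14–C15–C17. The last step is N-methylation of N5, N9 and N14 of the NH macrolactam 17.
2. The 17-membered ring is not closed end to end. The β-amino amide N5–C4–C3–C2(=O) is read as a latent azetidin-2-one, and the acyl carbon C2 is walked along the spermine nitrogens N5 → N9 → N14 → N1 (3-, 4- and 3-carbon spacers) by transamidative ring expansion, 4 → 8 → 13 → 17.
3. The first hop (4 → 8) occurs when (4R)-1-(3-chloropropyl)-4-undecylazetidin-2-one alkylates commercial N1,N4-bis-Boc-spermidine. After Boc removal the second and third hops (8 → 13 → 17) run as one base-induced cascade.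
4. The only stereocentre, C4 (R), is set before any ring exists, by titanium enolate addition of methyl acetate to the (R)-tert-butanesulfinyl imine of dodecanal; the β-amino ester is then closed to the β-lactam.
5. Ring order: azetidinone → 1,5-diazocan-2-one → (1,5,9-triazacyclotridecan-2-one, transient) → 1,5,9,14-tetraazacycloheptadecan-2-one.

Key step: step 8

Assumption (chemistry): the titanium enolate is taken to add to the Si face of the (R_S)-aldimine 3 through the usual chelated chair transition state, which corresponds to (R) at the new carbon; should the sense be opposite, only the enantiomer of the sulfinamide changes.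

**Route**

Step 1
Reactants: 1 dodecanal; 2 (R)-2-methylpropane-2-sulfinamide
Product: 3 (R_S,E)-N-dodecylidene-2-methylpropane-2-sulfinamide
Conditions: Ti(OEt)4 (2 equiv), THF, rt
Reagents that add atoms: none
Why: Lewis-acid-mediated condensation of an aldehyde with a sulfinamide (N-sulfinyl imine formation), in which Ti(OEt)4 activates the carbonyl and takes up the water, and the unbranched aldimine should form as the E isomer only.

Step 2
Reactants: 3 (R_S,E)-N-dodecylidene-2-methylpropane-2-sulfinamide; 4 methyl acetate
Product: 5 methyl (3R)-3-{[(R)-tert-butylsulfinyl]amino}tetradecanoate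
Conditions: 4, LDA, THF, −78 °C; ClTi(OiPr)3 (2 equiv); then 3, −78 °C; aq. NH4Cl
Reagents that add atoms: none
Why: Mannich-type addition of a titanium ester enolate to an N-sulfinyl aldimine, in which the closed chair-like six-membered transition state with titanium bound to the sulfinyl oxygen should deliver the enolate to the Si face of the (R_S)-imine and so set C3 as (R).

Step 3
Reactants: 5 methyl (3R)-3-{[(R)-tert-butylsulfinyl]amino}tetradecanoate
Product: 6 methyl (3R)-3-aminotetradecanoate hydrochloride
Conditions: HCl (4 M in dioxane), MeOH, rt; evaporation, trituration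
Reagents that add atoms: hydrogen chloride, Cl
Why: acid-mediated N–S cleavage (sulfinamide methanolysis) is fast at room temperature, leaves the methyl ester intact and does not touch the stereocentre.

Step 4
Reactants: 6 methyl (3R)-3-aminotetradecanoate hydrochloride
Product: 9 (4R)-4-undecylazetidin-2-one, via N-TMS amino ester 7 (not isolated), via N-TMS azetidinone 8 (not isolated)
Conditions: Et3N (2.2 equiv), TMSCl, Et2O, 0 °C; then tBuMgCl, 0 °C → rt; aq. NH4Cl
Reagents that add atoms: none
Why: Grignard-mediated cyclisation of an N-silyl β-amino ester (4-exo-trig acyl substitution by the magnesium amide), the standard entry to N-unsubstituted azetidinones, with C4 not involved in any bond change.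

Step 5
Reactants: 9 (4R)-4-undecylazetidin-2-one; 10 1-bromo-3-chloropropane
Product: 11 (4R)-1-(3-chloropropyl)-4-undecylazetidin-2-one
Conditions: powdered KOH, Bu4NBr (cat.), 10 (3 equiv), THF, rt
Reagents that add atoms: none
Why: solid–liquid phase-transfer N-alkylation of the lactam anion (SN2), known for 4-substituted azetidinones, in which bromide is displaced in preference to chloride.

Step 6
Reactants: 11 (4R)-1-(3-chloropropyl)-4-undecylazetidin-2-one; 12 N1,N4-bis-Boc-spermidine (tert-butyl N-(4-aminobutyl)-N-[3-(tert-butoxycarbonylamino)propyl]carbamate)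
Product: 14 tert-butyl N-[3-(tert-butoxycarbonylamino)propyl]-N-{4-[(4R)-2-oxo-4-undecyl-1,5-diazocan-1-yl]butyl}carbamate, via amino-azetidinone 13 (not isolated)
Conditions: 12 (2 equiv), NaI (cat.), K2CO3, MeCN, 80 °C
Reagents that add atoms: none
Why: SN2 amination with in-situ Finkelstein activation, followed by strain-driven transamidative ring expansion in which the new secondary amine attacks the β-lactam carbonyl through a six-membered tetrahedral intermediate (4 → 8); this converts the amine into an amide and should limit over-alkylation.

Step 7
Reactants: 14 tert-butyl N-[3-(tert-butoxycarbonylamino)propyl]-N-{4-[(4R)-2-oxo-4-undecyl-1,5-diazocan-1-yl]butyl}carbamate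
Product: 15 (4R)-1-{4-[(3-aminopropyl)amino]butyl}-4-undecyl-1,5-diazocan-2-one
Conditions: HCl (4 M in dioxane), CH2Cl2, rt; aq. NaOH work-up
Reagents that add atoms: none
Why: acidolytic cleavage of both tert-butyl carbamates (Boc removal), to which the tertiary eight-membered lactam and the stereocentre are inert.

Step 8
Reactants: 15 (4R)-1-{4-[(3-aminopropyl)amino]butyl}-4-undecyl-1,5-diazocan-2-one
Product: 17 (4R)-4-undecyl-1,5,9,14-tetraazacycloheptadecan-2-one, via 13-membered lactam 16 (not isolated)
Conditions: KH, H2N(CH2)3NH2 (KAPA, excess), rt; H2O quench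
Reagents that add atoms: none
Why: KAPA deprotonates the side-chain amines of 15; the butylene-tethered nitrogen (future N14) adds to the lactam carbonyl C2 to give a bicyclic tetrahedral intermediate whose C–N bond to the old amide nitrogen (future N9) breaks, enlarging the ring from 8 to 13 members (16), and the terminal NH2 (future N1) then repeats the process, 13 → 17. The closest known reaction type is the Zip reaction, the base-induced transamidative ring enlargement of N-(ω-aminoalkyl)lactams, including 4 → 8 → 13 sequences of β-lactam-derived diazocanones. Both rings arise by exo attack on the carbonyl (7-exo-trig, then 6-exo-trig) followed by opening of the bridging C–N bond, so no large ring is closed end to end and no high dilution is needed. No stereocentre is formed, and C4 is a spectator because no bond to it is made or broken. The selectivity needed is the direction of acyl migration, towards N1 and not back: relief of medium-ring strain drives the first hop, and the secondary lactam of 17 is deprotonated by KAPA to a stabilised amidate that cannot revert, whereas attack by the ring nitrogen N5 would only re-form the strained azetidinone.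

Step 9
Reactants: 17 (4R)-4-undecyl-1,5,9,14-tetraazacycloheptadecan-2-one
Product: 18 (4R)-5,9,14-trimethyl-4-undecyl-1,5,9,14-tetraazacycloheptadecan-2-one
Conditions: 37% aq. HCHO (excess), HCO2H, 95 °C
Reagents that add atoms: formaldehyde, C=O
Why: Eschweiler–Clarke reductive methylation converts the three secondary amines into N-methyl tertiary amines without quaternisation, reversible aminals between neighbouring nitrogens are drained through their iminium ions, and the secondary lactam N1–H is not methylated.

**Compound list**

1 | dodecanal | CCCCCCCCCCCC=O | starting material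
2 | (R)-2-methylpropane-2-sulfinamide | CC(C)(C)[S@@](=O)N | starting material
3 | (R_S,E)-N-dodecylidene-2-methylpropane-2-sulfinamide | CC(C)(C)[S@@](=O)/N=C/CCCCCCCCCCC | intermediate
4 | methyl acetate | CC(=O)OC | starting material
5 | methyl (3R)-3-{[(R)-tert-butylsulfinyl]amino}tetradecanoate | CCCCCCCCCCC[C@H](CC(=O)OC)N[S@](=O)C(C)(C)C | intermediate
6 | methyl (3R)-3-aminotetradecanoate hydrochloride | CCCCCCCCCCC[C@@H](N)CC(=O)OC.Cl | intermediate
7 | methyl (3R)-3-[(trimethylsilyl)amino]tetradecanoate | CCCCCCCCCCC[C@@H](N[Si](C)(C)C)CC(=O)OC | intermediate (not isolated)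
8 | (4R)-1-(trimethylsilyl)-4-undecylazetidin-2-one | CCCCCCCCCCC[C@@H]1CC(=O)N1[Si](C)(C)C | intermediate (not isolated)
9 | (4R)-4-undecylazetidin-2-one | CCCCCCCCCCC[C@@H]1CC(=O)N1 | intermediate
10 | 1-bromo-3-chloropropane | ClCCCBr | starting material
11 | (4R)-1-(3-chloropropyl)-4-undecylazetidin-2-one | CCCCCCCCCCC[C@@H]1CC(=O)N1CCCCl | intermediate
12 | N1,N4-bis-Boc-spermidine | NCCCCN(CCCNC(=O)OC(C)(C)C)C(=O)OC(C)(C)C | starting material
13 | tert-butyl N-[3-(tert-butoxycarbonylamino)propyl]-N-[4-({3-[(4R)-2-oxo-4-undecylazetidin-1-yl]propyl}amino)butyl]carbamate | CCCCCCCCCCC[C@@H]1CC(=O)N1CCCNCCCCN(CCCNC(=O)OC(C)(C)C)C(=O)OC(C)(C)C | intermediate (not isolated)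
14 | tert-butyl N-[3-(tert-butoxycarbonylamino)propyl]-N-{4-[(4R)-2-oxo-4-undecyl-1,5-diazocan-1-yl]butyl}carbamate | CCCCCCCCCCC[C@@H]1CC(=O)N(CCCCN(CCCNC(=O)OC(C)(C)C)C(=O)OC(C)(C)C)CCCN1 | intermediate
15 | (4R)-1-{4-[(3-aminopropyl)amino]butyl}-4-undecyl-1,5-diazocan-2-one | CCCCCCCCCCC[C@@H]1CC(=O)N(CCCCNCCCN)CCCN1 | intermediate
16 | (4R)-1-(3-aminopropyl)-4-undecyl-1,5,9-triazacyclotridecan-2-one | CCCCCCCCCCC[C@@H]1CC(=O)N(CCCN)CCCCNCCCN1 | intermediate (not isolated)
17 | (4R)-4-undecyl-1,5,9,14-tetraazacycloheptadecan-2-one | CCCCCCCCCCC[C@@H]1CC(=O)NCCCNCCCCNCCCN1 | intermediate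
18 | (4R)-5,9,14-trimethyl-4-undecyl-1,5,9,14-tetraazacycloheptadecan-2-one | CCCCCCCCCCC[C@@H]1CC(=O)NCCCN(C)CCCCN(C)CCCN1C | target

**Step count and risks**

Total step count: 9. Longest linear sequence: 9 steps (from dodecanal).

Steps most likely to fail:

1. Step 8 (key step). The acyl transfer through the seven-membered intermediate (8 → 13) may stall, the external amide base may open the lactam intermolecularly, or base-mediated β-elimination and re-addition of the amine may erode the configuration at C4. The fallback sets out from 15 and replaces ring expansion by a templated end-to-end macrolactamisation. Hydrolysis of the eight-membered lactam (6 M HCl, reflux) followed by esterification (SOCl2, MeOH) and liberation of the free base should give methyl (3R)-3-{[3-({4-[(3-aminopropyl)amino]butyl}amino)propyl]amino}tetradecanoate F1. Antimony-templated cyclisation of F1 (Sb(OEt)3, toluene, reflux, dilute), in which the four nitrogens gather on the metal and the terminal primary amine is acylated, should then close the 17-membered lactam. The route is rejoined at 17.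

2. Step 6. The amine may be alkylated twice before ring expansion takes it out of play, or the chloride may react too slowly and intermolecular aminolysis of the β-lactam may intervene. The fallback sets out from 12 and 11 and uses sulfonamide alkylation instead of amine alkylation. Treatment of 12 with 2-nitrobenzenesulfonyl chloride and Et3N should give tert-butyl N-[3-(tert-butoxycarbonylamino)propyl]-N-{4-[(2-nitrophenyl)sulfonylamino]butyl}carbamate F2. Alkylation of F2 with 11 (Cs2CO3, NaI, DMF), which can occur only once, should give tert-butyl N-[3-(tert-butoxycarbonylamino)propyl]-N-{4-[(2-nitrophenyl)sulfonyl{3-[(4R)-2-oxo-4-undecylazetidin-1-yl]propyl}amino]butyl}carbamate F3. Removal of the sulfonyl group with PhSH and K2CO3 should release 13, which ring-expands on warming. The route is rejoined at 14.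

3. Step 4. Intermolecular amidation and oligomerisation of the amino ester may compete with closure of the four-membered ring. The fallback sets out from 6 and activates the carboxyl group instead of the nitrogen. Saponification (LiOH, aq. THF) should give (3R)-3-aminotetradecanoic acid F4, which should cyclise under redox condensation with PPh3 and 2,2'-dipyridyl disulfide (MeCN, reflux, high dilution). The route is rejoined at 9.

**Further compounds**

F1 | step 8 | methyl (3R)-3-{[3-({4-[(3-aminopropyl)amino]butyl}amino)propyl]amino}tetradecanoate | CCCCCCCCCCC[C@@H](NCCCNCCCCNCCCN)CC(=O)OC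
F2 | step 6 | tert-butyl N-[3-(tert-butoxycarbonylamino)propyl]-N-{4-[(2-nitrophenyl)sulfonylamino]butyl}carbamate | O=S(=O)(NCCCCN(CCCNC(=O)OC(C)(C)C)C(=O)OC(C)(C)C)c1ccccc1[N+](=O)[O-]
F3 | step 6 | tert-butyl N-[3-(tert-butoxycarbonylamino)propyl]-N-{4-[(2-nitrophenyl)sulfonyl{3-[(4R)-2-oxo-4-undecylazetidin-1-yl]propyl}amino]butyl}carbamate | CCCCCCCCCCC[C@@H]1CC(=O)N1CCCN(CCCCN(CCCNC(=O)OC(C)(C)C)C(=O)OC(C)(C)C)S(=O)(=O)c1ccccc1[N+](=O)[O-]
F4 | step 4 | (3R)-3-aminotetradecanoic acid | CCCCCCCCCCC[C@@H](N)CC(=O)O
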